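**Retrosynthetic overview**

- The pyranone ring (O1–C2–C3–C4–C4a–C8a) is opened last at O1–C2. It is closed in the forward sense by a 6-endo oxa-Michael addition of an open-chain, achiral 2-aryl-1-(2,6-dihydroxyaryl)propenone, and catalyst-controlled protonation at C3 sets the only stereocentre (3S) in the final step.
- Enabling feature: on ring A the ketone carbon C4 (on C4a) is flanked by two equivalent ortho oxygens, the later O1 on C8a and the C5 hydroxyl. Either phenol therefore closes to the same ring and the other becomes the chelated 5-OH. C2 is an unsubstituted CH2, and C3 is the ketone α-carbon bearing ring B, so it can arise from an enolate.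
- The propenone is traced back to formaldehyde (C2, α-methylenation) and to a Pd-catalysed α-arylation (C3–aryl bond) of MOM-protected 2′,6′-dihydroxy-4′-methoxyacetophenone with a 6-bromochromene.
- Ring order: rings A and B are bought as benzenes, the 2,2-dimethylpyran ring on ring B is formed first (phenol + enal, oxa-6π), and the pyranone ring is formed last.

Key step: step 6

Assumption: the sense of induction of the bifunctional catalyst on this substrate class cannot be assigned in advance. The quinidine- or quinine-derived 9-epi squaramide 3-{[3,5-bis(trifluoromethyl)phenyl]amino}-4-[(6′-methoxycinchonan-9-yl)amino]cyclobut-3-ene-1,2-dione is used, and the pseudo-enantiomer that leads to the (3S)-ketone is identified by a test reaction.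

**Step 1**
Reactants: 1 4-bromo-3-methoxyphenol; 2 3-methylbut-2-enal
Product: 5 6-bromo-7-methoxy-2,2-dimethyl-2H-chromene, via cyclic boronate 3 (not isolated), via o-quinone methide 4 (not isolated)
Conditions: PhB(OH)2 (1 equiv), AcOH (cat.), PhMe, reflux, Dean–Stark
Reagents that add atoms: none
Why: Phenylboronic acid-templated ortho-condensation (cyclic boronate 3) and loss of PhB(OH)2 should give o-quinone methide 4, which closes by oxa-6π electrocyclisation to the 2,2-dimethyl-2H-chromene; condensation is expected at the unhindered ortho carbon para to OMe, which places Br at C6 and OMe at C7.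

**Step 2**
Reactants: 6 1-(2,6-dihydroxy-4-methoxyphenyl)ethan-1-one
Product: 7 1-[4-methoxy-2,6-bis(methoxymethoxy)phenyl]ethan-1-one
Conditions: NaH (2.5 equiv), MOMCl (2.5 equiv), DMF, 0 °C → rt
Reagents that add atoms: chloromethyl methyl ether (MOMCl), COCCl
Why: Williamson-type O-alkylation of the bis-phenoxide (NaH is needed because one hydroxyl is hydrogen-bonded to the ketone) masks both phenols for the basic enolate chemistry of steps 3 and 4.

**Step 3**
Reactants: 7 1-[4-methoxy-2,6-bis(methoxymethoxy)phenyl]ethan-1-one; 5 6-bromo-7-methoxy-2,2-dimethyl-2H-chromene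
Product: 8 1-[4-methoxy-2,6-bis(methoxymethoxy)phenyl]-2-(7-methoxy-2,2-dimethyl-2H-chromen-6-yl)ethan-1-one
Conditions: Pd2(dba)3 (1.5 mol %), Xantphos (3.6 mol %), NaOtBu (1.3 equiv), THF, 70 °C
Reagents that add atoms: none
Why: Pd-catalysed α-arylation of the methyl ketone enolate (Buchwald–Hartwig type) should be clean because the wide-bite-angle ligand favours mono-arylation, the di-ortho-substituted aryl ketone resists self-condensation, and the cyclic cis-alkene of the chromene is a poor Heck acceptor.

**Step 4**
Reactants: 8 1-[4-methoxy-2,6-bis(methoxymethoxy)phenyl]-2-(7-methoxy-2,2-dimethyl-2H-chromen-6-yl)ethan-1-one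
Product: 10 1-[4-methoxy-2,6-bis(methoxymethoxy)phenyl]-2-(7-methoxy-2,2-dimethyl-2H-chromen-6-yl)prop-2-en-1-one, via Mannich base 9 (not isolated)
Conditions: (CH2O)n (3 equiv), i-Pr2NH·CF3CO2H (1 equiv), THF, 65 °C
Reagents that add atoms: paraformaldehyde (as formaldehyde), C=O
Why: Mannich aminomethylation of the only enolisable position and β-elimination of the hindered amine from 9 (α-methylenation of an aryl benzyl ketone) should stop at the enone, which has no α-hydrogen left.

**Step 5**
Reactants: 10 1-[4-methoxy-2,6-bis(methoxymethoxy)phenyl]-2-(7-methoxy-2,2-dimethyl-2H-chromen-6-yl)prop-2-en-1-one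
Product: 12 1-(2,6-dihydroxy-4-methoxyphenyl)-2-(7-methoxy-2,2-dimethyl-2H-chromen-6-yl)prop-2-en-1-one, via bis-TMS ether 11 (not isolated)
Conditions: TMSOTf (4 equiv), 2,2′-bipyridyl (6 equiv), CH2Cl2, 0 °C; then H2O, 0 °C; cold extractive work-up, crude 12 used at once
Reagents that add atoms: none
Why: Silyl triflate/2,2′-bipyridyl cleavage of aromatic MOM ethers to aryl silyl ethers 11 and their hydrolysis need no protic acid or base, so the chromene and the non-enolisable enone should survive and the phenols are released in a weakly acidic bipyridinium buffer in which conjugate addition is slow.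

**Step 6**
Reactants: 12 1-(2,6-dihydroxy-4-methoxyphenyl)-2-(7-methoxy-2,2-dimethyl-2H-chromen-6-yl)prop-2-en-1-one
Product: 14 (3S)-5-hydroxy-7-methoxy-3-(7-methoxy-2,2-dimethyl-2H-chromen-6-yl)-2,3-dihydro-4H-chromen-4-one, via enol 13 (not isolated)
Conditions: quinidine- or quinine-derived squaramide (10 mol %, the appropriate pseudo-enantiomer for the (3S)-ketone), PhMe, −40 °C; then cold filtration through acid-washed silica
Reagents that add atoms: none
Why: Proposed new method: the quinuclidine nitrogen of the bifunctional catalyst should activate the non-chelated phenol of 12 as a general base while the squaramide N–H groups bind the carbonyl oxygen, so that the phenoxide adds to the CH2 terminus of the α-aryl vinyl ketone and the enol(ate) 13 stays hydrogen-bonded to the protonated catalyst, which returns the proton to C3 on one face. The closest known reaction types are amine–thiourea/squaramide-catalysed intramolecular oxa-Michael additions of phenols to enones (chromanone and flavanone synthesis) and bifunctional-catalyst conjugate addition–enantioselective protonation sequences of α-substituted acrylates and vinyl ketones; new is their combination on an α-aryl enone whose stereocentre is created only in the proton transfer. The pyranone ring is closed by O1–C2 bond formation in a 6-endo-trig oxa-Michael mode. The C3 stereocentre is set by catalyst-controlled, enantioface-selective C-protonation of the ion-paired enolate, with no substrate element biasing it, and the bulky ortho-methoxy-substituted ring B on C3 should give a large steric difference between the two faces in the chiral pocket. No regioselectivity is needed because the two hydroxyls ortho to the acyl group are equivalent, so either one gives the same ring and leaves the other as the 5-OH, which then chelates C4=O. What the step does need is that the catalysed pathway outruns uncatalysed closure and that the product is not enolised afterwards, which the non-polar solvent, the low temperature, the absence of any other base and the acidic filtration are meant to secure.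

**Compound list**

1 | 4-bromo-3-methoxyphenol | COc1cc(O)ccc1Br | starting material
2 | 3-methylbut-2-enal | CC(C)=CC=O | starting material
3 | 6-bromo-7-methoxy-4-(2-methylprop-1-en-1-yl)-2-phenyl-4H-1,3,2-benzodioxaborinine | COc1cc2OB(c3ccccc3)OC(C=C(C)C)c2cc1Br | intermediate (not isolated)
4 | 4-bromo-3-methoxy-6-(3-methylbut-2-en-1-ylidene)cyclohexa-2,4-dien-1-one | O=C1C=C(OC)C(Br)=CC1=CC=C(C)C | intermediate (not isolated)
5 | 6-bromo-7-methoxy-2,2-dimethyl-2H-chromene | COc1cc2OC(C)(C)C=Cc2cc1Br | intermediate
6 | 1-(2,6-dihydroxy-4-methoxyphenyl)ethan-1-one | CC(=O)c1c(O)cc(OC)cc1O | starting material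
7 | 1-[4-methoxy-2,6-bis(methoxymethoxy)phenyl]ethan-1-one | CC(=O)c1c(OCOC)cc(OC)cc1OCOC | intermediate
8 | 1-[4-methoxy-2,6-bis(methoxymethoxy)phenyl]-2-(7-methoxy-2,2-dimethyl-2H-chromen-6-yl)ethan-1-one | COCOc1cc(OC)cc(OCOC)c1C(=O)Cc1cc2C=CC(C)(C)Oc2cc1OC | intermediate
9 | 3-(diisopropylamino)-1-[4-methoxy-2,6-bis(methoxymethoxy)phenyl]-2-(7-methoxy-2,2-dimethyl-2H-chromen-6-yl)propan-1-one (racemic) | COCOc1cc(OC)cc(OCOC)c1C(=O)C(CN(C(C)C)C(C)C)c1cc2C=CC(C)(C)Oc2cc1OC | intermediate (not isolated)
10 | 1-[4-methoxy-2,6-bis(methoxymethoxy)phenyl]-2-(7-methoxy-2,2-dimethyl-2H-chromen-6-yl)prop-2-en-1-one | COCOc1cc(OC)cc(OCOC)c1C(=O)C(=C)c1cc2C=CC(C)(C)Oc2cc1OC | intermediate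
11 | 1-[4-methoxy-2,6-bis(trimethylsilyloxy)phenyl]-2-(7-methoxy-2,2-dimethyl-2H-chromen-6-yl)prop-2-en-1-one | C[Si](C)(C)Oc1cc(OC)cc(O[Si](C)(C)C)c1C(=O)C(=C)c1cc2C=CC(C)(C)Oc2cc1OC | intermediate (not isolated)
12 | 1-(2,6-dihydroxy-4-methoxyphenyl)-2-(7-methoxy-2,2-dimethyl-2H-chromen-6-yl)prop-2-en-1-one | COc1cc(O)c(C(=O)C(=C)c2cc3C=CC(C)(C)Oc3cc2OC)c(O)c1 | intermediate
13 | 7-methoxy-3-(7-methoxy-2,2-dimethyl-2H-chromen-6-yl)-2H-chromene-4,5-diol (enol of 14) | COc1cc(O)c2C(O)=C(c3cc4C=CC(C)(C)Oc4cc3OC)COc2c1 | intermediate (not isolated)
14 | (3S)-5-hydroxy-7-methoxy-3-(7-methoxy-2,2-dimethyl-2H-chromen-6-yl)-2,3-dihydro-4H-chromen-4-one | COc1cc(O)c2c(c1)OC[C@H](c1cc3c(cc1OC)OC(C)(C)C=C3)C2=O | target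

**Step count and risks**

Total step count: 6. Longest linear sequence: 5 steps (6 → 7 → 8 → 10 → 12 → 14; the chromene branch 1 → 5 joins at step 3 and is equally long).

Steps most likely to fail:

1. Step 6 (proposed new method). The proton transfer to C3 may discriminate the two faces poorly, uncatalysed ring closure may compete, and the amine catalyst may enolise and so racemise the product. Fallback with known chemistry, setting out from 12 and returning at 14: a catalytic amount of Et3N in CH2Cl2 at rt should close the ring without stereocontrol (classical oxa-Michael closure of α-methylene deoxybenzoins) to racemic 5-hydroxy-7-methoxy-3-(7-methoxy-2,2-dimethyl-2H-chromen-6-yl)chroman-4-one F1. Noyori-type asymmetric transfer hydrogenation with dynamic kinetic resolution [RuCl(p-cymene)((S,S)-TsDPEN), HCO2H/Et3N, EtOAc, rt] should then funnel both enantiomers into one alcohol, because C3 epimerises under the conditions and only the matched ketone is reduced. By analogy with tetralone-type ketones this is expected to be the cis-(3S,4S)-7-methoxy-3-(7-methoxy-2,2-dimethyl-2H-chromen-6-yl)chromane-4,5-diol F2. Oxidation of the benzylic alcohol with activated MnO2 in CH2Cl2, a neutral and non-enolising medium, should return the ketone 14 with C3 intact.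

2. Step 5. When the phenols are liberated (silyl ether hydrolysis and work-up in the presence of bipyridyl), the ring may close prematurely and without stereocontrol before the chiral catalyst is present. Fallback setting out from 10 and returning at 12: TESOTf/2,2′-bipyridyl (CH2Cl2, 0 °C) should convert both aryl MOM ethers directly into triethylsilyl ethers, giving 1-[4-methoxy-2,6-bis(triethylsilyloxy)phenyl]-2-(7-methoxy-2,2-dimethyl-2H-chromen-6-yl)prop-2-en-1-one F3. F3 is expected to be stable to chromatography and can be freed from all base. The phenols are then unmasked with HF·pyridine/pyridine in THF at −30 °C, an acidic fluoride medium in which no phenoxide is present, to reach 12.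

3. Step 1. Condensation may occur at the hindered ortho carbon between OH and OMe (regioisomeric chromene), and the bromine-deactivated phenol may react sluggishly. Fallback setting out from 1 and returning at 5: O-alkylation with 3-chloro-3-methylbut-1-yne (K2CO3, KI, CuI cat., acetone, reflux) should give the aryl propargyl ether 1-bromo-2-methoxy-4-[(2-methylbut-3-yn-2-yl)oxy]benzene F4. Heating (N,N-diethylaniline, 190 °C) should then lead by aromatic Claisen rearrangement, 1,5-hydrogen shift and oxa-6π electrocyclisation to 5.

**Further compounds**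

F1 | step 6 | racemic 5-hydroxy-7-methoxy-3-(7-methoxy-2,2-dimethyl-2H-chromen-6-yl)-2,3-dihydro-4H-chromen-4-one | COc1cc(O)c2c(c1)OCC(c1cc3c(cc1OC)OC(C)(C)C=C3)C2=O
F2 | step 6 | (3S,4S)-7-methoxy-3-(7-methoxy-2,2-dimethyl-2H-chromen-6-yl)-3,4-dihydro-2H-chromene-4,5-diol (cis) | COc1cc(O)c2c(c1)OC[C@H](c1cc3c(cc1OC)OC(C)(C)C=C3)[C@@H]2O
F3 | step 5 | 1-[4-methoxy-2,6-bis(triethylsilyloxy)phenyl]-2-(7-methoxy-2,2-dimethyl-2H-chromen-6-yl)prop-2-en-1-one | CC[Si](CC)(CC)Oc1cc(OC)cc(O[Si](CC)(CC)CC)c1C(=O)C(=C)c1cc2C=CC(C)(C)Oc2cc1OC
F4 | step 1 | 1-bromo-2-methoxy-4-[(2-methylbut-3-yn-2-yl)oxy]benzene | COc1cc(OC(C)(C)C#C)ccc1Br
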